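**Retrosynthetic overview**

1. The target is a cis-fused γ-lactone/1,2-dioxane. One cationic annulation divides it into (R)-3-hydroperoxy-4-oxopentanoic acid 8 and enyne 15, forming C4–C5 and O–C6 of the dioxane together with the lactone C–O bond.
2. Enabling feature: C4 of the lactone ring is a ketone-level carbon γ to the carboxyl, so it can become a five-membered acyloxocarbenium ion. The C3–O–O unit on the adjacent ring carbon places the distal peroxide oxygen where it closes the six-membered ring C3–O–O–C6–C5–C4 onto the tertiary cation that the alkene leaves at C6.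
3. The C6 side chain is carried as an alkyne. It makes the C6 cation propargylic and is the slim axial group that sets C6; diimide then reduces it to the alkane.
4. Ring order: lactone ring first (in situ), then the dioxane ring, both in step 9. C3 is set beforehand by organocatalytic peroxidation of enal 3 and relays to C4 and C6.
5. Fragments: the enal comes from methyl 2,2-dimethoxypropanoate; the enyne from an aryl Grignard reagent, 1,8-dibromooctane and 2-methylbut-1-en-3-yne.

Key step: step 9

Remark: plakortolide numbering is used for positions (C1 lactone carbonyl, C3 peroxy methine, C4 lactone quaternary carbon, C6 peroxy quaternary carbon; target 3R,4R,6S). Keto acid 8 is drawn open-chain although it should equilibrate with its cyclic hemiketal (pseudo-acid) form, which leads to the same cation 17.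

**Route**

Step 1
Reactants: 1 methyl 2,2-dimethoxypropanoate
Product: 2 2,2-dimethoxypropanal
Conditions: i-Bu2AlH (1.05 equiv), CH2Cl2, −78 °C; then aq. work-up
Reagents that add atoms: none
Why: Partial ester reduction with i-Bu2AlH at low temperature, in which the two α-methoxy groups stabilise the tetrahedral aluminium hemiacetal by chelation so that the aldehyde is released only on work-up.

Step 2
Reactants: 2 2,2-dimethoxypropanal
Product: 3 (E)-4,4-dimethoxypent-2-enal
Conditions: Ph3P=CHCHO, toluene, 80 °C
Reagents that add atoms: (triphenylphosphoranylidene)acetaldehyde, O=CC=P(c1ccccc1)(c1ccccc1)c1ccccc1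
Why: Wittig olefination with the stabilised formylmethylene ylide should give the (E)-enal, and the aldehyde has no α-hydrogen, so self-condensation cannot compete.

Step 3
Reactants: 4 2,3-dimethylbut-2-ene
Product: 5 2-hydroperoxy-2-methoxypropane
Conditions: O3, CH2Cl2/MeOH, −78 °C; N2 purge; used as a solution
Reagents that add atoms: ozone, [O-][O+]=O; methanol, CO
Why: Ozonolysis in methanol (Criegee mechanism), in which the carbonyl oxide from the tetrasubstituted alkene is trapped by methanol to give the α-methoxy hydroperoxide and acetone.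

Step 4
Reactants: 3 (E)-4,4-dimethoxypent-2-enal; 5 2-hydroperoxy-2-methoxypropane
Product: 6 (R)-4,4-dimethoxy-3-[(2-methoxypropan-2-yl)peroxy]pentanal
Conditions: (R)-2-[diphenyl(trimethylsilyloxy)methyl]pyrrolidine (10 mol%), PhCO2H (10 mol%), toluene, 0 °C
Reagents that add atoms: none
Why: Iminium-catalysed enantioselective conjugate addition of a hydroperoxide to an enal (oxa-Michael addition), in which the (R)-diarylprolinol silyl ether shields one face of the (E)-iminium ion so that the peroxide oxygen should add to the open face of C3 and give the (R)-peroxide, while the acid co-catalyst protonates the enamine before it can close to the epoxide.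

Step 5
Reactants: 6 (R)-4,4-dimethoxy-3-[(2-methoxypropan-2-yl)peroxy]pentanal
Product: 7 (R)-4,4-dimethoxy-3-[(2-methoxypropan-2-yl)peroxy]pentanoic acid
Conditions: NaClO2, NaH2PO4, 2-methyl-2-butene, t-BuOH/H2O, 0 °C
Reagents that add atoms: sodium chlorite, [Na+].[O-]Cl=O
Why: Pinnick oxidation converts the aldehyde to the acid without touching the dialkyl peroxide or the C3 stereocentre, and 2-methyl-2-butene scavenges the hypochlorous acid.

Step 6
Reactants: 7 (R)-4,4-dimethoxy-3-[(2-methoxypropan-2-yl)peroxy]pentanoic acid
Product: 8 (R)-3-hydroperoxy-4-oxopentanoic acid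
Conditions: 0.5 M aq. HCl/THF (1:3), 0 °C to rt; extracted and used at once
Reagents that add atoms: water, O
Why: Acid-catalysed hydrolysis removes the peroxyketal (to the hydroperoxide) and the dimethyl ketal (to the methyl ketone) in one operation, and dilute acid at low temperature is chosen because acid-catalysed enolisation towards the oxygen-bearing C3 is slow, so the stereocentre should survive.

Step 7
Reactants: 9 (4-bromophenoxy)(tert-butyl)dimethylsilane; 10 1,8-dibromooctane
Product: 12 [4-(8-bromooctyl)phenoxy](tert-butyl)dimethylsilane, via aryl Grignard reagent 11 (not isolated)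
Conditions: Mg, THF, reflux; then 10 (3 equiv), Li2CuCl4 (3 mol%), THF, −10 °C to rt
Reagents that add atoms: none
Why: Kochi-type copper-catalysed coupling of an aryl Grignard reagent with a primary alkyl bromide, with the excess of dibromide suppressing double coupling.

Step 8
Reactants: 13 2-methylbut-1-en-3-yne; 12 [4-(8-bromooctyl)phenoxy](tert-butyl)dimethylsilane
Product: 15 tert-butyldimethyl[4-(11-methyldodec-11-en-9-yn-1-yl)phenoxy]silane, via lithium acetylide 14 (not isolated)
Conditions: 13 (2 equiv), n-BuLi, THF, −78 °C; then 12, DMPU, −78 °C to rt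
Reagents that add atoms: none
Why: SN2 alkylation of a lithium acetylide with a primary bromide in THF/DMPU, to which the aryl silyl ether is inert.

Step 9
Reactants: 8 (R)-3-hydroperoxy-4-oxopentanoic acid; 15 tert-butyldimethyl[4-(11-methyldodec-11-en-9-yn-1-yl)phenoxy]silane
Product: 18 (3R,4aR,7aR)-3-{10-[4-(tert-butyldimethylsilyloxy)phenyl]dec-1-yn-1-yl}-3,4a-dimethyl-3,4,4a,7a-tetrahydrofuro[3,2-c][1,2]dioxin-6(7H)-one, via bis-silyl derivative 16 (not isolated), via acyloxocarbenium triflate 17 (not isolated)
Conditions: MSTFA (2.5 equiv), CH2Cl2, 0 °C, volatiles removed; Me3SiOTf (1.1 equiv), CH2Cl2, −78 °C, 10 min; then 15 (1.5 equiv), −78 to −40 °C; pH 7 buffer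
Reagents that add atoms: none
Why: Proposed new method: after neutral persilylation (16), Me3SiOTf silylates the ketone, the silyl ester carbonyl closes on it (5-exo-trig) and loss of (Me3Si)2O gives the five-membered acyloxocarbenium ion 17, to which the CH2 terminus of enyne 15 adds (Prins-type) to form C4–C5 and a tertiary propargylic cation at C6; the distal, silylated peroxide oxygen captures this cation in a six-membered closure (Markovnikov, both former alkene carbons in the ring) and releases Me3Si+, which regenerates Me3SiOTf. The closest known reaction types are the [3+2] annulation of silylperoxy carbenium ions with alkenes to 1,2-dioxolanes and the capture of β-peroxy oxocarbenium ions (from 1,2-dioxetanes and Me3SiOTf) by carbonyl compounds to 1,2,4-trioxanes; here the peroxide sits one carbon further from the cation and an alkene replaces the carbonyl partner. C4 is controlled by C3: the alkene should add cis to the peroxy group (inside attack on the envelope of a five-membered oxocarbenium ion whose neighbouring oxygen substituent is pseudo-equatorial), and this is the adduct that closes to the cis-fused bicycle. C6 is controlled in the chair-like closure, in which the slim alkynyl group takes the axial position syn to the axial lactone oxygen and the methyl group the equatorial one (methyl groups at C4 and C6 cis); reversible ionisation of the tertiary propargylic C–O bond would lead to the same, more stable epimer. The step needs attack at the CH2 end of the enyne (secured by the tertiary propargylic cation that only this mode gives), alkene over arene attack (the para-substituted aryl silyl ether is less nucleophilic than a 1,1-disubstituted alkene) and capture of 17 before it fragments (secured by pre-forming 17 at −78 °C with irreversible loss of the non-nucleophilic disiloxane).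

Step 10
Reactants: 18 (3R,4aR,7aR)-3-{10-[4-(tert-butyldimethylsilyloxy)phenyl]dec-1-yn-1-yl}-3,4a-dimethyl-3,4,4a,7a-tetrahydrofuro[3,2-c][1,2]dioxin-6(7H)-one
Product: 19 (3S,4aR,7aR)-3-{10-[4-(tert-butyldimethylsilyloxy)phenyl]decyl}-3,4a-dimethyl-3,4,4a,7a-tetrahydrofuro[3,2-c][1,2]dioxin-6(7H)-one
Conditions: KO2CN=NCO2K (large excess, in portions), AcOH, pyridine/MeOH, 0 °C to rt
Reagents that add atoms: none
Why: Diimide reduction (syn hydrogen transfer from HN=NH generated in situ) saturates the alkyne via the cis-alkene and, unlike catalytic hydrogenation, leaves the O–O bond intact; no stereocentre is touched, and the C6 descriptor changes from R to S only because the side-chain priority drops.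

Step 11
Reactants: 19 (3S,4aR,7aR)-3-{10-[4-(tert-butyldimethylsilyloxy)phenyl]decyl}-3,4a-dimethyl-3,4,4a,7a-tetrahydrofuro[3,2-c][1,2]dioxin-6(7H)-one
Product: 20 plakortolide S, (3S,4aR,7aR)-3-[10-(4-hydroxyphenyl)decyl]-3,4a-dimethyl-3,4,4a,7a-tetrahydrofuro[3,2-c][1,2]dioxin-6(7H)-one
Conditions: Bu4NF, AcOH (1:1), THF, 0 °C
Reagents that add atoms: none
Why: Fluoride-mediated cleavage of the aryl silyl ether, buffered with AcOH so that the medium stays non-basic and the β-peroxy lactone does not undergo E1cB ring opening.

**Compound list**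

1 | methyl 2,2-dimethoxypropanoate | COC(=O)C(C)(OC)OC | starting material
2 | 2,2-dimethoxypropanal | CC(OC)(OC)C=O | intermediate
3 | (E)-4,4-dimethoxypent-2-enal | CC(OC)(OC)/C=C/C=O | intermediate
4 | 2,3-dimethylbut-2-ene | CC(C)=C(C)C | starting material
5 | 2-hydroperoxy-2-methoxypropane | COC(C)(C)OO | intermediate
6 | (R)-4,4-dimethoxy-3-[(2-methoxypropan-2-yl)peroxy]pentanal | CC(OC)(OC)[C@H](OOC(C)(C)OC)CC=O | intermediate
7 | (R)-4,4-dimethoxy-3-[(2-methoxypropan-2-yl)peroxy]pentanoic acid | CC(OC)(OC)[C@H](OOC(C)(C)OC)CC(=O)O | intermediate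
8 | (R)-3-hydroperoxy-4-oxopentanoic acid | CC(=O)[C@H](OO)CC(=O)O | intermediate
9 | (4-bromophenoxy)(tert-butyl)dimethylsilane | CC(C)(C)[Si](C)(C)Oc1ccc(Br)cc1 | starting material
10 | 1,8-dibromooctane | BrCCCCCCCCBr | starting material
11 | {4-[(tert-butyldimethylsilyl)oxy]phenyl}magnesium bromide | CC(C)(C)[Si](C)(C)Oc1ccc([Mg]Br)cc1 | intermediate
12 | [4-(8-bromooctyl)phenoxy](tert-butyl)dimethylsilane | CC(C)(C)[Si](C)(C)Oc1ccc(CCCCCCCCBr)cc1 | intermediate
13 | 2-methylbut-1-en-3-yne | C=C(C)C#C | starting material
14 | lithium 3-methylbut-3-en-1-yn-1-ide | [Li]C#CC(C)=C | intermediate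
15 | tert-butyldimethyl[4-(11-methyldodec-11-en-9-yn-1-yl)phenoxy]silane | C=C(C)C#CCCCCCCCCc1ccc(O[Si](C)(C)C(C)(C)C)cc1 | intermediate
16 | trimethylsilyl (R)-4-oxo-3-[(trimethylsilyl)peroxy]pentanoate | CC(=O)[C@H](OO[Si](C)(C)C)CC(=O)O[Si](C)(C)C | intermediate
17 | (4R)-5-methyl-2-oxo-4-[(trimethylsilyl)peroxy]-3,4-dihydro-2H-furan-1-ium trifluoromethanesulfonate | CC1=[O+]C(=O)C[C@H]1OO[Si](C)(C)C.[O-]S(=O)(=O)C(F)(F)F | intermediate
18 | (3R,4aR,7aR)-3-{10-[4-(tert-butyldimethylsilyloxy)phenyl]dec-1-yn-1-yl}-3,4a-dimethyl-3,4,4a,7a-tetrahydrofuro[3,2-c][1,2]dioxin-6(7H)-one | C[C@]1(C#CCCCCCCCCc2ccc(O[Si](C)(C)C(C)(C)C)cc2)C[C@@]2(C)OC(=O)C[C@H]2OO1 | intermediate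
19 | (3S,4aR,7aR)-3-{10-[4-(tert-butyldimethylsilyloxy)phenyl]decyl}-3,4a-dimethyl-3,4,4a,7a-tetrahydrofuro[3,2-c][1,2]dioxin-6(7H)-one | C[C@]1(CCCCCCCCCCc2ccc(O[Si](C)(C)C(C)(C)C)cc2)C[C@@]2(C)OC(=O)C[C@H]2OO1 | intermediate
20 | plakortolide S, (3S,4aR,7aR)-3-[10-(4-hydroxyphenyl)decyl]-3,4a-dimethyl-3,4,4a,7a-tetrahydrofuro[3,2-c][1,2]dioxin-6(7H)-one (3R,4R,6S in plakortolide numbering) | C[C@]1(CCCCCCCCCCc2ccc(O)cc2)C[C@@]2(C)OC(=O)C[C@H]2OO1 | target

**Step count and risks**

Total steps: 11. Longest linear sequence: 8 steps (1, 2, 4, 5, 6, 9, 10, 11).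

Most likely to fail:

1. Step 9 (proposed new method). Lewis-acid-induced fragmentation of the α-silylperoxy cation (Hock-type C–C cleavage or collapse to a dioxetane) may outrun capture by the weakly nucleophilic enyne, or facial selectivity in the C–C bond formation may be poor. The fallback is stepwise and uses known reaction types; it sets out from Grignard reagent 11 and from 16/17 (made from 8 as in step 9) and comes back at 19.
   - The aryl Grignard reagent 11 is coupled with commercial 1,10-dibromodecane (Li2CuCl4) to [4-(10-bromodecyl)phenoxy](tert-butyl)dimethylsilane F1.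
   - F1 is coupled (Li2CuCl4, THF/NMP) with [3-(trimethylsilyl)prop-1-en-2-yl]magnesium bromide F2, prepared from commercial 2-bromoallyltrimethylsilane and Mg, to give the allylsilane tert-butyldimethyl(4-{11-[(trimethylsilyl)methyl]dodec-11-en-1-yl}phenoxy)silane F3.
   - Cation 17 is intercepted by F3 in a Hosomi–Sakurai allylation; allylsilanes are far more nucleophilic than the enyne and are established partners for cyclic oxocarbenium ions in the presence of silyl peroxides. Aqueous work-up should give (4R,5R)-5-{12-[4-(tert-butyldimethylsilyloxy)phenyl]-2-methylidenedodecyl}-4-hydroperoxy-5-methyldihydrofuran-2(3H)-one F4.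
   - Cycloperoxymercuration (Hg(OAc)2, CH2Cl2; 6-exo, Markovnikov) should give the acetoxymercuriomethyl dioxane F5 as a mixture of C6 epimers.
   - Hydrodemercuration (Bu3SnH) should give 19 together with its C6 epimer F6, to be separated by chromatography. This fallback gives up the one-operation annulation and the control of C6.

2. Step 4. Addition to the hindered enal (quaternary γ-carbon) may be slow, the enamine intermediate may close to the epoxide, or face discrimination may be insufficient. The fallback replaces asymmetric catalysis by classical resolution; it sets out from 3 (with 5) and comes back at 7.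
   - Addition catalysed by pyrrolidine/PhCO2H gives racemic 4,4-dimethoxy-3-[(2-methoxypropan-2-yl)peroxy]pentanal F7.
   - Pinnick oxidation gives the racemic acid F8.
   - Fractional crystallisation with 1-phenylethylamine (whichever enantiomer gives the less soluble salt with the R acid) should furnish the salt 1-phenylethylammonium (R)-4,4-dimethoxy-3-[(2-methoxypropan-2-yl)peroxy]pentanoate F9; cold aqueous citric acid then liberates 7.

3. Step 10. Saturation of the hindered cis-alkene intermediate next to the quaternary C6 may stall, and prolonged treatment may erode the peroxide. The fallback enters the key step at the alkane oxidation level; it sets out from 12 and comes back at 19.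
   - Bromide 12 is converted (Mg, THF) into {8-[4-(tert-butyldimethylsilyloxy)phenyl]octyl}magnesium bromide F10.
   - F10 is coupled (Li2CuCl4) with commercial 4-bromo-2-methylbut-1-ene to tert-butyldimethyl[4-(11-methyldodec-11-en-1-yl)phenoxy]silane F11.
   - Used in step 9 in place of 15, F11 should give 19 directly. Without the alkynyl group the closure at C6 is expected to be unselective, so the C6 epimer F12 would have to be separated.

Further compounds

F1 | step 9 | [4-(10-bromodecyl)phenoxy](tert-butyl)dimethylsilane | CC(C)(C)[Si](C)(C)Oc1ccc(CCCCCCCCCCBr)cc1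
F2 | step 9 | [3-(trimethylsilyl)prop-1-en-2-yl]magnesium bromide | C=C([Mg]Br)C[Si](C)(C)C
F3 | step 9 | tert-butyldimethyl(4-{11-[(trimethylsilyl)methyl]dodec-11-en-1-yl}phenoxy)silane | C=C(C[Si](C)(C)C)CCCCCCCCCCc1ccc(O[Si](C)(C)C(C)(C)C)cc1
F4 | step 9 | (4R,5R)-5-{12-[4-(tert-butyldimethylsilyloxy)phenyl]-2-methylidenedodecyl}-4-hydroperoxy-5-methyldihydrofuran-2(3H)-one | C=C(CCCCCCCCCCc1ccc(O[Si](C)(C)C(C)(C)C)cc1)C[C@@]2(C)OC(=O)C[C@H]2OO
F5 | step 9 | {[(4aR,7aR)-3-{10-[4-(tert-butyldimethylsilyloxy)phenyl]decyl}-4a-methyl-6-oxohexahydrofuro[3,2-c][1,2]dioxin-3-yl]methyl}mercury acetate (C6 epimers) | CC(=O)O[Hg]CC1(CCCCCCCCCCc2ccc(O[Si](C)(C)C(C)(C)C)cc2)C[C@@]2(C)OC(=O)C[C@H]2OO1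
F6 | step 9 | (3R,4aR,7aR)-3-{10-[4-(tert-butyldimethylsilyloxy)phenyl]decyl}-3,4a-dimethyl-3,4,4a,7a-tetrahydrofuro[3,2-c][1,2]dioxin-6(7H)-one (C6 epimer of 19) | C[C@@]1(CCCCCCCCCCc2ccc(O[Si](C)(C)C(C)(C)C)cc2)C[C@@]2(C)OC(=O)C[C@H]2OO1
F7 | step 4 | racemic 4,4-dimethoxy-3-[(2-methoxypropan-2-yl)peroxy]pentanal | CC(OC)(OC)C(OOC(C)(C)OC)CC=O
F8 | step 4 | racemic 4,4-dimethoxy-3-[(2-methoxypropan-2-yl)peroxy]pentanoic acid | CC(OC)(OC)C(OOC(C)(C)OC)CC(=O)O
F9 | step 4 | 1-phenylethylammonium (R)-4,4-dimethoxy-3-[(2-methoxypropan-2-yl)peroxy]pentanoate (amine stereochemistry not shown) | CC(OC)(OC)[C@H](OOC(C)(C)OC)CC(=O)[O-].CC([NH3+])c1ccccc1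
F10 | step 10 | {8-[4-(tert-butyldimethylsilyloxy)phenyl]octyl}magnesium bromide | CC(C)(C)[Si](C)(C)Oc1ccc(CCCCCCCC[Mg]Br)cc1
F11 | step 10 | tert-butyldimethyl[4-(11-methyldodec-11-en-1-yl)phenoxy]silane | C=C(C)CCCCCCCCCCc1ccc(O[Si](C)(C)C(C)(C)C)cc1
F12 | step 10 | (3R,4aR,7aR)-3-{10-[4-(tert-butyldimethylsilyloxy)phenyl]decyl}-3,4a-dimethyl-3,4,4a,7a-tetrahydrofuro[3,2-c][1,2]dioxin-6(7H)-one (C6 epimer of 19, same structure as F6) | C[C@@]1(CCCCCCCCCCc2ccc(O[Si](C)(C)C(C)(C)C)cc2)C[C@@]2(C)OC(=O)C[C@H]2OO1
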